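**Conventions.** Isocoumarin atoms are numbered C1, O2, C3, C4, C4a, C5–C8, C8a (ring A = benzene ring, ring B = pyranone ring). The butyrolactone is ring C with primed atoms O1′, C2′(=O), C3′(OH), C4′H2, C5′. Compound numbers are those of the steps and the compound list below.

## Analysis of the target

Target 19 is an 8-hydroxy-6-methoxyisocoumarin whose C3 carries, through one methylene group, the fully substituted C5′ of an α-hydroxy-γ-butyrolactone. There are two stereocentres: C3′ (S, secondary carbinol α to the lactone carbonyl) and C5′ (R, bearing the ring oxygen, a dichloromethyl group and two methylene groups). They stand 1,3 across ring C, with the hydroxyl group cis to the dichloromethyl group. C5′ is the hard centre: its two methylene arms differ only at the next atom and the CHCl2 group is of similar size, so neither a reagent nor a neighbouring centre tells its faces apart easily. The sensitive points all lie in ring C: basic opening frees a tertiary alkoxide next to CHCl2 (closure to a chloro-epoxide), C3′–H can epimerise, the C–Cl bonds exclude hydrogenolysis, and any intermediate with a carbonyl group at the future C3 would be a β-acyloxy ketone and would eliminate the lactone oxygen. Ring A shows the feature on which the strategy rests: the adjacent carbons C4a and C8a carry the two carbon substituents C4 and C1, the oxygen on C8 sits directly beside C8a, and the second oxygen is on C6. This is the pattern of a 3,5-dioxygenated aryne C4a≡C8a that has taken up a carbon nucleophile at C4a and a carbon electrophile at C8a. The synthesis is hard because C5′ must be set with an alkyne arm in place, and because ring B must be built on a base-labile chiral lactone without passing through a β-acyloxy carbonyl compound.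

## Retrosynthetic reasoning

**19 ⇒ 18.** Only C–O bonds are cut: the C3′ hydroxyl group is masked as a benzyl ether and the C8 hydroxyl group as a methyl ether. Both masks are needed anyway, since a free alcohol or phenol would add to the aryne of the key step. Both fall in one Lewis-acid operation, the peri methyl ether being singled out by chelation to the C1 carbonyl.

**18 ⇒ 7 + 15 (key disconnection).** Three bonds of ring B are cut at once: C4–C4a, C1–C8a and O2–C3. What remains is the terminal alkyne 7, the aryne precursor 15 and a one-carbon unit at the carboxyl oxidation level taken from the gas phase. The cut is made here for three reasons. Ring A then comes from a cheap symmetrical phenol with no ortho carbon substituent to install. The C8 oxygen itself decides which aryne carbon receives the alkyne and which the carboxyl group. C3 enters as an alkyne carbon, so no β-acyloxy ketone ever exists. The forward reaction must add the copper acetylide of 7 to the aryne carbon remote from the methoxy group, trap the aryl–copper bond beside that methoxy group as a carboxylate, and close the carboxylate onto the alkyne in the 6-endo sense.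

**15 ⇒ 13 ⇒ 9 ⇒ 8.** The O–S bond and the C–Si bond of 15 are cut back to phenol 8. The phenolic oxygen serves first as the anchor of a carbamate directing group and then as the leaving group of the aryne precursor. Three routine steps are the price of the key step, about what a pre-halogenated benzoate for a cross-coupling would cost.

**7 ⇒ 6 ⇒ 4.** After removal of the benzyl ether, the C5′–CH2(propargyl) bond and the lactone bond O1′–C2′ are cut. This leaves the dichloromethyl ketone 4, in which C3′–O and the carboxyl group are tied up as an acetonide that later acts as the acyl donor for ring C. The propargyl group is added as a nucleophile (an allenylboron reagent) because structure rules out the other orders: a propargyl ketone would isomerise to an allenyl ketone, and making the alkyne from an aldehyde once ring C exists would pass through a β-acyloxy aldehyde. The forward reaction must choose one face of a ketone flanked by CHCl2 and CH2, which is left to a chiral catalyst, and then translactonise.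

**4 ⇒ 3 ⇒ 1.** The two C–Cl bonds are cut back to a diazo carbon, and diazoketone 3 to acid 1, the acetonide of the natural S hydroxy diacid. C3′ thus comes from the chiral pool with the right configuration, and the free carboxyl carbon of 1 is exactly the carbon that becomes C5′.

## Alternatives that were turned down

**Alternative 1:** (textbook) Disconnection of C3–C4 and O2–C3. Forward: lateral lithiation of the o-toluate A1, Claisen-type acylation with the Weinreb amide A2 to the keto ester A3, then acid-induced cyclodehydration to 18. Turned down because A3 carries the lactone oxygen of ring C β to the new ketone. A3 is more acidic than A1 and is deprotonated at once under the conditions of its formation, and acid is needed for ring closure; either way β-elimination would open ring C and destroy C5′. The benzylic anion of A1 is also a hard base that would attack the lactone carbonyl of A2, epimerise C3′ and metalate the CHCl2 group. A2 itself needs a CH2–C=O arm on C5′, i.e. a tertiary aldol prone to retro-aldol cleavage. The route is no shorter and spreads risk over three places.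

**Alternative 2:** Disconnection of C4–C4a and O2–C3 on a pre-functionalised ring A. Forward: Sonogashira coupling of 7 with the iodo acid A4 and cyclisation of the alkynyl acid A5 in the same pot. Turned down as key step for three reasons. A4 needs iodine and carboxyl placed ortho to each other on the dimethoxy ring by stepwise substitution chemistry that costs as much as 15. Under the basic palladium–copper conditions the carboxylate of A5 can close 5-exo to an alkylidene phthalide as well as 6-endo. It forms one C–C bond where the aryne step forms two. The disconnection is kept in reserve in a two-step form.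

**Alternative 3:** Ring A from acyclic carbons. Forward: Diels–Alder reaction of the electron-rich diene A6 with the diynoate A7 and aromatisation by loss of the acetal substituents to the salicylate A8, which has the C8 hydroxyl and C6 methoxy groups already differentiated; then lactonisation onto the remaining alkyne. Turned down because A7 costs two further steps on the valuable chiral alkyne 7 (bromination and a copper-mediated diyne coupling). A conjugated diynoate offers the diene two triple bonds and two Michael positions, and the ketene acetal would have to be heated with an α-alkoxy lactone. Six ring carbons would be built that commerce supplies in 8, with no stereochemical gain.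

Key step: step 8

**Assumption:** the enantiomer of the biphenol catalyst for step 3 is chosen so that tertiary alcohol 5 is formed.

## Route

Step 1
Reactants: 1 [(4S)-2,2-dimethyl-5-oxo-1,3-dioxolan-4-yl]acetic acid
Product: 3 (5S)-5-(3-diazo-2-oxopropyl)-2,2-dimethyl-1,3-dioxolan-4-one, via acid chloride 2 (not isolated)
Conditions: (COCl)2, DMF (cat.), CH2Cl2, 0 °C to rt; evaporate; TMSCHN2 (2 equiv), THF/MeCN, 0 °C to rt
Reagents that add atoms: (trimethylsilyl)diazomethane, C[Si](C)(C)C=[N+]=[N-]; for intermediate 2 only: oxalyl chloride, O=C(Cl)C(Cl)=O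
Why: Acid chloride formation and C-acylation of a silyl diazoalkane (diazoketone synthesis as in the Arndt–Eistert sequence), chloride removing the silyl group; the acetonide keeps the C3′ oxygen and the future C2′ carboxyl masked, and the neutral conditions leave the α-stereocentre untouched.

Step 2
Reactants: 3 (5S)-5-(3-diazo-2-oxopropyl)-2,2-dimethyl-1,3-dioxolan-4-one
Product: 4 (5S)-5-(3,3-dichloro-2-oxopropyl)-2,2-dimethyl-1,3-dioxolan-4-one
Conditions: PhICl2 (1.1 equiv), pyridine (10 mol %), CH2Cl2, 0 °C, dark
Reagents that add atoms: (dichloroiodo)benzene, ClI(Cl)c1ccccc1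
Why: Halogenative dediazotisation of an α-diazo ketone by a dichloride of trivalent iodine: the diazo carbon takes up electrophilic chlorine, nitrogen leaves and chloride fills the vacancy, so both chlorines arrive on one carbon without a free carbene and hence without Wolff rearrangement.

Step 3
Reactants: 4 (5S)-5-(3,3-dichloro-2-oxopropyl)-2,2-dimethyl-1,3-dioxolan-4-one
Product: 6 (3S,5S)-5-(dichloromethyl)-3-hydroxy-5-(prop-2-yn-1-yl)dihydrofuran-2(3H)-one, via tertiary alcohol 5 (not isolated)
Conditions: allenylB(pin) (1.5 equiv), 3,3′-Br2-BINOL (15 mol %, the antipode that furnishes 5), toluene, rt to 40 °C; then 1 M HCl, THF, rt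
Reagents that add atoms: allenylboronic acid pinacol ester, C=C=CB1OC(C)(C)C(C)(C)O1
Why: Chiral-biphenol-catalysed propargylation of a ketone with an allenylboronate (SE2′ through a closed six-membered transition state, giving the terminal homopropargylic alkyne); the carbonyl face is chosen by the catalyst, since the resident centre is β to the carbonyl and held in a poorly chelating acetonide, so C5′ should form mainly as drawn. Acid then frees the tertiary alcohol, which closes ring C by 5-exo-trig attack on the activated dioxolanone carbonyl.

Step 4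
Reactants: 6 (3S,5S)-5-(dichloromethyl)-3-hydroxy-5-(prop-2-yn-1-yl)dihydrofuran-2(3H)-one
Product: 7 (3S,5S)-3-(benzyloxy)-5-(dichloromethyl)-5-(prop-2-yn-1-yl)dihydrofuran-2(3H)-one
Conditions: BnOC(=NH)CCl3 (1.5 equiv), TfOH (5 mol %), CH2Cl2/cyclohexane, 0 °C to rt
Reagents that add atoms: benzyl 2,2,2-trichloroacetimidate, N=C(OCc1ccccc1)C(Cl)(Cl)Cl
Why: Acid-catalysed O-benzylation with a trichloroacetimidate, the base-free method for α-hydroxy esters and lactones, so C3′ cannot epimerise and ring C is never exposed to alkoxide; the ether blocks O–H addition to the aryne in step 8.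

Step 5
Reactants: 8 3,5-dimethoxyphenol
Product: 9 3,5-dimethoxyphenyl propan-2-ylcarbamate
Conditions: i-PrNCO (1.3 equiv), Et3N (0.2 equiv), CH2Cl2, rt
Reagents that add atoms: 2-isocyanatopropane, CC(C)N=C=O
Why: Addition of a phenol to an isocyanate gives the N-monoalkyl carbamate, a strong ortho director that can later be removed under mild base.

Step 6
Reactants: 9 3,5-dimethoxyphenyl propan-2-ylcarbamate
Product: 13 3,5-dimethoxy-2-(trimethylsilyl)phenyl propan-2-ylcarbamate, via N-silyl carbamate 10 (not isolated), via aryllithium 11 (not isolated), via bis-silyl carbamate 12 (not isolated)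
Conditions: TBSOTf (1.05 equiv), TMEDA (1.1 equiv), Et2O, 0 °C to rt; TMEDA (2 equiv), n-BuLi (2 equiv), −78 °C; TMSCl (3 equiv), −78 °C to rt; aq. NaHSO4
Reagents that add atoms: chlorotrimethylsilane, C[Si](C)(C)Cl; for intermediates 10 to 12 only: tert-butyldimethylsilyl trifluoromethanesulfonate, CC(C)(C)[Si](C)(C)OS(=O)(=O)C(F)(F)F, and n-butyllithium, [Li]CCCC
Why: Directed ortho-metalation: after N-silylation in situ the carbamate is the strongest director, and C2 (equivalent to C6 by symmetry) lies between it and a methoxy group, whereas C4 is flanked only by two methoxy groups; the aryllithium is silylated and the N–Si bond is hydrolysed on acidic work-up.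

Step 7
Reactants: 13 3,5-dimethoxy-2-(trimethylsilyl)phenyl propan-2-ylcarbamate
Product: 15 3,5-dimethoxy-2-(trimethylsilyl)phenyl trifluoromethanesulfonate, via silylphenol 14 (not isolated)
Conditions: DBU (1.5 equiv), Et2NH (1.2 equiv), MeCN, 40 °C; then PhNTf2 (1.5 equiv), rt
Reagents that add atoms: N-phenylbis(trifluoromethanesulfonimide), O=S(=O)(N(c1ccccc1)S(=O)(=O)C(F)(F)F)C(F)(F)F
Why: Base-induced E1cB cleavage of the N-monoalkyl carbamate (the isocyanate is trapped by the amine as a urea) and triflation of the phenoxide in the same pot give the ortho-silylaryl triflate, the standard fluoride-triggered aryne precursor.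

Step 8
Reactants: 7 (3S,5S)-3-(benzyloxy)-5-(dichloromethyl)-5-(prop-2-yn-1-yl)dihydrofuran-2(3H)-one; 15 3,5-dimethoxy-2-(trimethylsilyl)phenyl trifluoromethanesulfonate
Product: 18 (3S,5R)-3-(benzyloxy)-5-(dichloromethyl)-5-[(6,8-dimethoxy-1-oxo-1H-isochromen-3-yl)methyl]dihydrofuran-2(3H)-one, via aryne 16 (not isolated), via alkynylbenzoate 17 (not isolated)
Conditions: 15 (1.5 equiv), (IPr)CuCl [IPr = 1,3-bis(2,6-diisopropylphenyl)imidazol-2-ylidene] (10 mol %), CsF (3 equiv), Cs2CO3 (1 equiv), CO2 (1 atm), MeCN, 60 °C
Reagents that add atoms: carbon dioxide, O=C=O; for intermediate 17 only: cesium fluoride (counter-ion), [Cs+].[F-]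
Why: Fluoride strips the silyl group of 15 and triflate leaves, giving aryne 16, across whose strained triple bond the (IPr)Cu acetylide of 7 (formed with carbonate) adds by carbocupration. The methoxy oxygen beside the triple bond (future C8) withdraws inductively and distorts the aryne so that the remote carbon (future C4a) is the more electrophilic one: the acetylide carbon bonds there and copper ends on C8a next to oxygen, while the second methoxy group (future C6) is too far from the triple bond to matter. The ortho-alkynyl arylcopper then inserts CO2 to give carboxylate 17, which fixes C1 on C8a. Ring B closes by 6-endo-dig anti attack of a carboxylate oxygen on the copper-bound alkyne (O2–C3), and the C4–Cu bond is protonated by the next molecule of 7, which returns the acetylide. The closest known reaction type is the N-heterocyclic-carbene–copper-catalysed three-component synthesis of isocoumarins from arynes, terminal alkynes and CO2. No stereocentre is formed: C3′ and C5′ are spectators, the benzyl ether prevents O–H addition to the aryne, and anhydrous fluoride and carbonate should leave ring C closed. The step needs three selectivities: the sense of aryne addition (secured by the C8 methoxy group), carboxylation before protonation of the arylcopper (secured by the CO2 atmosphere and the aprotic medium), and 6-endo over 5-exo closure (favoured by soft monovalent copper on an alkyne polarised towards the carbon remote from the ring, and by the unstrained six-membered vinylcopper).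

Step 9
Reactants: 18 (3S,5R)-3-(benzyloxy)-5-(dichloromethyl)-5-[(6,8-dimethoxy-1-oxo-1H-isochromen-3-yl)methyl]dihydrofuran-2(3H)-one
Product: 19 (3S,5R)-5-(dichloromethyl)-3-hydroxy-5-[(8-hydroxy-6-methoxy-1-oxo-1H-isochromen-3-yl)methyl]dihydrofuran-2(3H)-one
Conditions: BCl3 (4 equiv), C6HMe5 (3 equiv), CH2Cl2, −78 to 0 °C; aq. NaHCO3
Reagents that add atoms: none
Why: Lewis-acid ether cleavage: BCl3 removes the benzyl group (the cation is trapped by pentamethylbenzene in a Friedel–Crafts reaction) and, through a six-membered chelate with the C1 carbonyl, only the peri methyl ether at C8; the C6 methyl ether, both lactones and the CHCl2 group should be inert at this temperature, and no stereocentre is touched.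

## Compound list

1 | [(4S)-2,2-dimethyl-5-oxo-1,3-dioxolan-4-yl]acetic acid | OC(=O)C[C@@H]1OC(C)(C)OC1=O | starting material
2 | [(4S)-2,2-dimethyl-5-oxo-1,3-dioxolan-4-yl]acetyl chloride | ClC(=O)C[C@@H]1OC(C)(C)OC1=O | intermediate
3 | (5S)-5-(3-diazo-2-oxopropyl)-2,2-dimethyl-1,3-dioxolan-4-one | [N-]=[N+]=CC(=O)C[C@@H]1OC(C)(C)OC1=O | intermediate
4 | (5S)-5-(3,3-dichloro-2-oxopropyl)-2,2-dimethyl-1,3-dioxolan-4-one | ClC(Cl)C(=O)C[C@@H]1OC(C)(C)OC1=O | intermediate
5 | (5S)-5-[(2S)-2-(dichloromethyl)-2-hydroxypent-4-yn-1-yl]-2,2-dimethyl-1,3-dioxolan-4-one | C#CC[C@@](O)(C(Cl)Cl)C[C@@H]1OC(C)(C)OC1=O | intermediate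
6 | (3S,5S)-5-(dichloromethyl)-3-hydroxy-5-(prop-2-yn-1-yl)dihydrofuran-2(3H)-one | C#CC[C@@]1(C(Cl)Cl)C[C@H](O)C(=O)O1 | intermediate
7 | (3S,5S)-3-(benzyloxy)-5-(dichloromethyl)-5-(prop-2-yn-1-yl)dihydrofuran-2(3H)-one | C#CC[C@@]1(C(Cl)Cl)C[C@H](OCc2ccccc2)C(=O)O1 | intermediate
8 | 3,5-dimethoxyphenol | COc1cc(O)cc(OC)c1 | starting material
9 | 3,5-dimethoxyphenyl propan-2-ylcarbamate | COc1cc(OC)cc(OC(=O)NC(C)C)c1 | intermediate
10 | 3,5-dimethoxyphenyl [tert-butyl(dimethyl)silyl](propan-2-yl)carbamate | COc1cc(OC)cc(OC(=O)N(C(C)C)[Si](C)(C)C(C)(C)C)c1 | intermediate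
11 | 2-lithio derivative of 10 (lithium on the ring carbon between the carbamate oxygen and a methoxy group) | [Li]c1c(OC)cc(OC)cc1OC(=O)N(C(C)C)[Si](C)(C)C(C)(C)C | intermediate
12 | 3,5-dimethoxy-2-(trimethylsilyl)phenyl [tert-butyl(dimethyl)silyl](propan-2-yl)carbamate | COc1cc(OC)c([Si](C)(C)C)c(OC(=O)N(C(C)C)[Si](C)(C)C(C)(C)C)c1 | intermediate
13 | 3,5-dimethoxy-2-(trimethylsilyl)phenyl propan-2-ylcarbamate | COc1cc(OC)c([Si](C)(C)C)c(OC(=O)NC(C)C)c1 | intermediate
14 | 3,5-dimethoxy-2-(trimethylsilyl)phenol | COc1cc(OC)c([Si](C)(C)C)c(O)c1 | intermediate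
15 | 3,5-dimethoxy-2-(trimethylsilyl)phenyl trifluoromethanesulfonate | COc1cc(OC)c([Si](C)(C)C)c(OS(=O)(=O)C(F)(F)F)c1 | intermediate
16 | 1,2-didehydro-3,5-dimethoxybenzene (3,5-dimethoxybenzyne) | COC1=CC(OC)=CC#C1 | intermediate
17 | cesium 2-{3-[(2S,4S)-4-(benzyloxy)-2-(dichloromethyl)-5-oxooxolan-2-yl]prop-1-yn-1-yl}-4,6-dimethoxybenzoate | COc1cc(OC)c(C([O-])=O)c(C#CC[C@@]2(C(Cl)Cl)C[C@H](OCc3ccccc3)C(=O)O2)c1.[Cs+] | intermediate
18 | (3S,5R)-3-(benzyloxy)-5-(dichloromethyl)-5-[(6,8-dimethoxy-1-oxo-1H-isochromen-3-yl)methyl]dihydrofuran-2(3H)-one | COc1cc(OC)c2c(=O)oc(C[C@@]3(C(Cl)Cl)C[C@H](OCc4ccccc4)C(=O)O3)cc2c1 | intermediate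
19 | (3S,5R)-5-(dichloromethyl)-3-hydroxy-5-[(8-hydroxy-6-methoxy-1-oxo-1H-isochromen-3-yl)methyl]dihydrofuran-2(3H)-one | COc1cc(O)c2c(=O)oc(C[C@@]3(C(Cl)Cl)C[C@H](O)C(=O)O3)cc2c1 | target

The descriptor at C5′ changes from S (alkyne compounds 6, 7, 17) to R (isocoumarins 18, 19) only because the CIP priority of the side arm rises when the alkyne becomes ring B; the spatial arrangement is the same throughout.

## Step count and least certain steps

Total step count: 9. Longest linear sequence: 6 steps (steps 1, 2, 3, 4, 8 and 9, from 1).

**Step 8 (key step).** What is most likely to go wrong is loss of chemoselectivity among the copper intermediates: protonation of the arylcopper before it is carboxylated, or 5-exo instead of 6-endo closure. A second risk is base-mediated epimerisation at C3′ at the temperature needed for aryne release. The fallback sets out from 7 and returns to the route at 18. Sonogashira coupling of 7 with methyl 2,4-dimethoxy-6-{[(trifluoromethyl)sulfonyl]oxy}benzoate F1 (Pd(PPh3)2Cl2, CuI, Et3N, DMF) would give the ortho-alkynylbenzoate F2. A cationic catalyst of monovalent gold (Ph3PAuCl/AgOTf, wet 1,2-dichloroethane) would then close ring B in the 6-endo sense, with loss of the ester methyl group, to give 18.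

**Step 3.** What is most likely to go wrong is poor facial selectivity at the ketone. The two groups flanking the carbonyl (CHCl2 and CH2) differ little in size, the catalyst class was developed on methyl ketones, and an uncatalysed background addition to this activated ketone would erode the selectivity further. The fallback sets out from 4 and returns at 6. It gives up catalyst control and relies on separation of diastereomers, which is possible here because C3′ comes from the chiral pool. Barbier propargylation (propargyl bromide, indium metal, THF/aq. NH4Cl) would give both carbinols, 5 and its epimer (5S)-5-[(2R)-2-(dichloromethyl)-2-hydroxypent-4-yn-1-yl]-2,2-dimethyl-1,3-dioxolan-4-one F3. Acid lactonisation would give 6 and its C5′ epimer (3S,5R)-5-(dichloromethyl)-3-hydroxy-5-(prop-2-yn-1-yl)dihydrofuran-2(3H)-one F4, a cis/trans pair of hydroxy lactones to be separated by chromatography. Every molecule of 6 obtained this way is still a single enantiomer.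

**Step 9.** What is most likely to go wrong is loss of selectivity between the two aryl methyl ethers on warming, or benzylation of the electron-rich ring A if the benzyl cation escapes the scavenger. The fallback sets out from 6 and returns at 19. Alcohol 6 would be protected instead as the 4-methoxybenzyl ether (3S,5S)-5-(dichloromethyl)-3-[(4-methoxybenzyl)oxy]-5-(prop-2-yn-1-yl)dihydrofuran-2(3H)-one F5 (4-methoxybenzyl trichloroacetimidate, catalytic acid). The conditions of step 8 with 15 would lead through the cesium alkynylbenzoate F6 (not isolated) to the 4-methoxybenzyl-protected isocoumarin F7. Oxidative removal of the 4-methoxybenzyl group (DDQ, CH2Cl2/pH 7 buffer) would give the alcohol (3S,5R)-5-(dichloromethyl)-5-[(6,8-dimethoxy-1-oxo-1H-isochromen-3-yl)methyl]-3-hydroxydihydrofuran-2(3H)-one F8. BCl3 at −78 °C would then have only the peri methyl ether to cleave, giving 19.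

**Step 6.** What is most likely to go wrong is metalation at the wrong site (C4, between the two methoxy groups) or anionic migration of the carbamoyl group to carbon if the aryllithium warms before it is silylated. The fallback sets out from 8 and returns at 14. Ortho-bromination of 8 (N-bromosuccinimide, catalytic diisopropylamine, CH2Cl2) would give 2-bromo-3,5-dimethoxyphenol F9, and O-silylation (hexamethyldisilazane) the silyl ether (2-bromo-3,5-dimethoxyphenoxy)trimethylsilane F10. Bromine–lithium exchange with n-BuLi at −78 °C would give the aryllithium (2-lithio-3,5-dimethoxyphenoxy)trimethylsilane F11. Its 1,3-shift of silicon from oxygen to carbon (retro-Brook rearrangement) would give the lithium salt of 14, which is triflated as in the second half of step 7.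

## Further compounds

F1 | step 8 | methyl 2,4-dimethoxy-6-{[(trifluoromethyl)sulfonyl]oxy}benzoate | COC(=O)c1c(OC)cc(OC)cc1OS(=O)(=O)C(F)(F)F
F2 | step 8 | methyl 2-{3-[(2S,4S)-4-(benzyloxy)-2-(dichloromethyl)-5-oxooxolan-2-yl]prop-1-yn-1-yl}-4,6-dimethoxybenzoate | COC(=O)c1c(OC)cc(OC)cc1C#CC[C@@]2(C(Cl)Cl)C[C@H](OCc3ccccc3)C(=O)O2
F3 | step 3 | (5S)-5-[(2R)-2-(dichloromethyl)-2-hydroxypent-4-yn-1-yl]-2,2-dimethyl-1,3-dioxolan-4-one | C#CC[C@](O)(C(Cl)Cl)C[C@@H]1OC(C)(C)OC1=O
F4 | step 3 | (3S,5R)-5-(dichloromethyl)-3-hydroxy-5-(prop-2-yn-1-yl)dihydrofuran-2(3H)-one | C#CC[C@]1(C(Cl)Cl)C[C@H](O)C(=O)O1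
F5 | step 9 | (3S,5S)-5-(dichloromethyl)-3-[(4-methoxybenzyl)oxy]-5-(prop-2-yn-1-yl)dihydrofuran-2(3H)-one | C#CC[C@@]1(C(Cl)Cl)C[C@H](OCc2ccc(OC)cc2)C(=O)O1
F6 | step 9 | cesium 2-{3-[(2S,4S)-2-(dichloromethyl)-4-[(4-methoxybenzyl)oxy]-5-oxooxolan-2-yl]prop-1-yn-1-yl}-4,6-dimethoxybenzoate | COc1cc(OC)c(C([O-])=O)c(C#CC[C@@]2(C(Cl)Cl)C[C@H](OCc3ccc(OC)cc3)C(=O)O2)c1.[Cs+]
F7 | step 9 | (3S,5R)-5-(dichloromethyl)-5-[(6,8-dimethoxy-1-oxo-1H-isochromen-3-yl)methyl]-3-[(4-methoxybenzyl)oxy]dihydrofuran-2(3H)-one | COc1cc(OC)c2c(=O)oc(C[C@@]3(C(Cl)Cl)C[C@H](OCc4ccc(OC)cc4)C(=O)O3)cc2c1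
F8 | step 9 | (3S,5R)-5-(dichloromethyl)-5-[(6,8-dimethoxy-1-oxo-1H-isochromen-3-yl)methyl]-3-hydroxydihydrofuran-2(3H)-one | COc1cc(OC)c2c(=O)oc(C[C@@]3(C(Cl)Cl)C[C@H](O)C(=O)O3)cc2c1
F9 | step 6 | 2-bromo-3,5-dimethoxyphenol | COc1cc(O)c(Br)c(OC)c1
F10 | step 6 | (2-bromo-3,5-dimethoxyphenoxy)trimethylsilane | COc1cc(O[Si](C)(C)C)c(Br)c(OC)c1
F11 | step 6 | (2-lithio-3,5-dimethoxyphenoxy)trimethylsilane | [Li]c1c(OC)cc(OC)cc1O[Si](C)(C)C
A1 | alternative 1 | methyl 2,4-dimethoxy-6-methylbenzoate | COC(=O)c1c(C)cc(OC)cc1OC
A2 | alternative 1 | 2-[(2R,4S)-4-(benzyloxy)-2-(dichloromethyl)-5-oxooxolan-2-yl]-N-methoxy-N-methylacetamide | CON(C)C(=O)C[C@@]1(C(Cl)Cl)C[C@H](OCc2ccccc2)C(=O)O1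
A3 | alternative 1 | methyl 2-{3-[(2R,4S)-4-(benzyloxy)-2-(dichloromethyl)-5-oxooxolan-2-yl]-2-oxopropyl}-4,6-dimethoxybenzoate | COC(=O)c1c(CC(=O)C[C@@]2(C(Cl)Cl)C[C@H](OCc3ccccc3)C(=O)O2)cc(OC)cc1OC
A4 | alternative 2 | 2-iodo-4,6-dimethoxybenzoic acid | OC(=O)c1c(I)cc(OC)cc1OC
A5 | alternative 2 | 2-{3-[(2S,4S)-4-(benzyloxy)-2-(dichloromethyl)-5-oxooxolan-2-yl]prop-1-yn-1-yl}-4,6-dimethoxybenzoic acid | OC(=O)c1c(OC)cc(OC)cc1C#CC[C@@]2(C(Cl)Cl)C[C@H](OCc3ccccc3)C(=O)O2
A6 | alternative 3 | 1,3-dimethoxy-1-[(trimethylsilyl)oxy]buta-1,3-diene | COC(=C)C=C(OC)O[Si](C)(C)C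
A7 | alternative 3 | methyl 6-[(2S,4S)-4-(benzyloxy)-2-(dichloromethyl)-5-oxooxolan-2-yl]hexa-2,4-diynoate | COC(=O)C#CC#CC[C@@]1(C(Cl)Cl)C[C@H](OCc2ccccc2)C(=O)O1
A8 | alternative 3 | methyl 2-{3-[(2S,4S)-4-(benzyloxy)-2-(dichloromethyl)-5-oxooxolan-2-yl]prop-1-yn-1-yl}-6-hydroxy-4-methoxybenzoate | COC(=O)c1c(O)cc(OC)cc1C#CC[C@@]2(C(Cl)Cl)C[C@H](OCc3ccccc3)C(=O)O2
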